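The oxane is cut at C5–C6 (O1; C2 carries the CH2CH2–ring B chain, C4 the axial OH, C6 ring A). C6 is bonded to O1 and is also benzylic to the electron-rich, 3,4-dioxygenated ring A. Opened up, it becomes the ArCH2–O group of a ring A benzyl-type ether on the C2 carbinol, whose C–H bonds are the weakest point of the molecule towards oxidation. Mediated anodic hydride removal at that carbon and capture of the oxocarbenium ion by a pendant enol acetate should forge C5–C6, close the ring as the C4 ketone and relay C2 to C6 (cis) in one operation. The precursor is this (S)-ether bearing a 2-acetoxyallyl arm, with ring B masked as a pivalate.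

Key step: step 7

Assumption: with the numbering above the target is (2S,4S,6S), the C2 and C6 substituents cis-diequatorial and the C4 hydroxyl axial; 4-(3-hydroxypropyl)-2-methoxyphenol and (4-benzyloxy-3-methoxyphenyl)methanol are taken as catalogue compounds; the Re-face preference of (R)-TRIP is taken from the accepted transition-state model and would be checked on the homopropargylic alcohol by chiral HPLC against material made with the antipodal acid.

Step 1
Reactants: 1 4-(3-hydroxypropyl)-2-methoxyphenol (dihydroconiferyl alcohol); 2 pivaloyl chloride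
Product: 3 4-(3-hydroxypropyl)-2-methoxyphenyl pivalate
Conditions: aq NaOH (1.05 equiv), THF, 0 °C; PivCl (1.05 equiv)
Reagents that add atoms: none
Why: Schotten–Baumann acylation, in which only the phenol (far more acidic than the primary alcohol) is ionised by hydroxide, so the phenoxide should be pivaloylated while the neutral aliphatic hydroxyl is left free.

Step 2
Reactants: 3 4-(3-hydroxypropyl)-2-methoxyphenyl pivalate
Product: 4 2-methoxy-4-(3-oxopropyl)phenyl pivalate
Conditions: TEMPO (10 mol %), PhI(OAc)2 (1.1 equiv), CH2Cl2, rt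
Reagents that add atoms: none
Why: Oxoammonium-catalysed (TEMPO) oxidation of a primary alcohol stops at the aldehyde and should not touch the aryl pivalate or the acyl-deactivated arene.

Step 3
Reactants: 4 2-methoxy-4-(3-oxopropyl)phenyl pivalate; 5 allenylboronic acid pinacol ester
Product: 7 4-[(3S)-3-hydroxyhex-5-yn-1-yl]-2-methoxyphenyl pivalate, via pinacol borate ester 6 (not isolated)
Conditions: (R)-TRIP [(R)-3,3′-bis(2,4,6-triisopropylphenyl)-1,1′-binaphthyl-2,2′-diyl hydrogen phosphate] (10 mol %), 4 Å MS, toluene, −20 °C; then aqueous work-up, SiO2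
Reagents that add atoms: none
Why: Chiral phosphoric acid-catalysed propargylboration, in which the acid hydrogen-bonds a boronate oxygen and the formyl C–H in a closed six-membered transition state so that the allenyl group is delivered with allenyl-to-propargyl transposition to the Re face of 4, setting the S carbinol that becomes C2 of the oxane.

Step 4
Reactants: 8 (4-benzyloxy-3-methoxyphenyl)methanol
Product: 9 (4-benzyloxy-3-methoxyphenyl)methyl 2,2,2-trichloroacetimidate
Conditions: Cl3CCN (1.5 equiv), DBU (10 mol %), CH2Cl2, 0 °C; used without storage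
Reagents that add atoms: trichloroacetonitrile, ClC(Cl)(Cl)C#N
Why: Base-catalysed addition of a benzylic alcohol to trichloroacetonitrile (imidate formation) is routine for alkoxybenzyl alcohols and gives the benzyl donor for the next step.

Step 5
Reactants: 7 4-[(3S)-3-hydroxyhex-5-yn-1-yl]-2-methoxyphenyl pivalate; 9 (4-benzyloxy-3-methoxyphenyl)methyl 2,2,2-trichloroacetimidate
Product: 10 4-[(3S)-3-[(4-benzyloxy-3-methoxyphenyl)methoxy]hex-5-yn-1-yl]-2-methoxyphenyl pivalate
Conditions: 9 (1.5 equiv), PPTS (10 mol %), CH2Cl2, 0 °C → rt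
Reagents that add atoms: none
Why: Acid-catalysed trichloroacetimidate etherification transfers the stabilised 3,4-dialkoxybenzyl cation to the secondary alcohol without base, so the aryl pivalate and the terminal alkyne should survive, and the carbinol configuration is kept because its C–O bond is not broken.

Step 6
Reactants: 10 4-[(3S)-3-[(4-benzyloxy-3-methoxyphenyl)methoxy]hex-5-yn-1-yl]-2-methoxyphenyl pivalate
Product: 11 (4S)-4-[(4-benzyloxy-3-methoxyphenyl)methoxy]-6-(3-methoxy-4-pivaloyloxyphenyl)hex-1-en-2-yl acetate
Conditions: [Ru(p-cymene)Cl2]2 (2 mol %), P(2-furyl)3 (4 mol %), Na2CO3 (8 mol %), AcOH (2 equiv), toluene, 80 °C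
Reagents that add atoms: acetic acid, CC(=O)O
Why: Ruthenium-catalysed Markovnikov hydro-acyloxylation of a terminal alkyne with a carboxylic acid gives the 2-acetoxy-1-alkene regioselectively under weakly acidic, buffered conditions that ethers and esters tolerate.

Step 7
Reactants: 11 (4S)-4-[(4-benzyloxy-3-methoxyphenyl)methoxy]-6-(3-methoxy-4-pivaloyloxyphenyl)hex-1-en-2-yl acetate
Product: 13 4-{2-[(2S,6S)-6-(4-benzyloxy-3-methoxyphenyl)-4-oxooxan-2-yl]ethyl}-2-methoxyphenyl pivalate, via oxocarbenium ion 12 (not isolated)
Conditions: DDQ (20 mol %), LiClO4 (0.1 M), 2,6-dichloropyridine (1 equiv), AcOH (3 equiv), 4 Å MS, MeCN–ClCH2CH2Cl (1:1), undivided cell, RVC anode, Pt-wire cathode, controlled anode potential at the DDQH2/DDQ wave, rt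
Reagents that add atoms: none
Why: Proposed new method: DDQ should take a hydride (electron transfer, then loss of the benzylic hydrogen) from the OCH2 of the ring A benzyl-type ether of 11 to give the (E)-oxocarbenium ion 12, the terminal carbon of the enol acetate then adds to it to forge C5–C6, the acetyl group is passed on to acetic acid, and DDQH2 is re-oxidised at the anode while protons are reduced at the cathode. The closest known reaction type is the cyclisation of p-alkoxybenzyl ethers onto tethered enol acetates with stoichiometric DDQ (or catalytic DDQ with MnO2 as terminal oxidant), and anodic regeneration of DDQ is known for other benzylic dehydrogenations, so only their combination on this substrate is new. The oxane closes in a 6-endo-trig mode, since both the C=O+ bond that is attacked and the enol C=C lie inside the new ring. The new C6 stereocentre is controlled by C2: in the chair transition state the C2 side chain and the aryl group of the (E)-oxocarbenium ion are both equatorial, which should give the 2,6-cis ketone. The step needs oxidation at the ring A benzylic ether CH2 and not at the benzylic CH2 of ring B, the PhCH2O group or the enol acetate; this is secured by the low oxidation potential of the dialkoxy ring A and the oxygen stabilisation of its cation, by the pivalate that makes ring B electron-poor, and by an anode potential held at the mediator couple, below the oxidation onset of 11 found by cyclic voltammetry.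

Step 8
Reactants: 13 4-{2-[(2S,6S)-6-(4-benzyloxy-3-methoxyphenyl)-4-oxooxan-2-yl]ethyl}-2-methoxyphenyl pivalate
Product: 15 4-{2-[(2S,4S,6S)-6-(4-benzyloxy-3-methoxyphenyl)-4-hydroxyoxan-2-yl]ethyl}-2-methoxyphenol, via axial alcohol pivalate 14 (not isolated)
Conditions: LiBH(sec-Bu)3 (1.3 equiv), THF, −78 °C; then MeOH, K2CO3 (0.5 equiv), −78 °C → rt; aq NH4Cl
Reagents that add atoms: none
Why: The bulky trialkylborohydride should attack the chair oxanone from the equatorial direction (steric approach control, away from the axial hydrogens at C2 and C6) to set the axial 4S alcohol, and only then, with the ketone gone and retro-oxa-Michael opening excluded, does methoxide cleave the aryl pivalate by transesterification.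

Step 9
Reactants: 15 4-{2-[(2S,4S,6S)-6-(4-benzyloxy-3-methoxyphenyl)-4-hydroxyoxan-2-yl]ethyl}-2-methoxyphenol
Product: 16 4-{2-[(2S,4S,6S)-4-hydroxy-6-(4-hydroxy-3-methoxyphenyl)oxan-2-yl]ethyl}-2-methoxyphenol (target)
Conditions: H2 (1 atm), Pd/C (10 wt %), EtOAc–MeOH, rt, stopped at full conversion
Reagents that add atoms: none
Why: Hydrogenolysis of an aryl benzyl ether over Pd/C is faster than cleavage of the cyclic benzylic C6–O1 bond in a neutral solvent, so the second phenol should be released without opening the oxane or disturbing the three stereocentres.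

Compound list
1 | 4-(3-hydroxypropyl)-2-methoxyphenol (dihydroconiferyl alcohol) | COc1cc(CCCO)ccc1O | starting material
2 | pivaloyl chloride | CC(C)(C)C(Cl)=O | starting material
3 | 4-(3-hydroxypropyl)-2-methoxyphenyl pivalate | COc1cc(CCCO)ccc1OC(=O)C(C)(C)C | intermediate
4 | 2-methoxy-4-(3-oxopropyl)phenyl pivalate | COc1cc(CCC=O)ccc1OC(=O)C(C)(C)C | intermediate
5 | allenylboronic acid pinacol ester | C=C=CB1OC(C)(C)C(C)(C)O1 | starting material
6 | 2-methoxy-4-[(3S)-3-(4,4,5,5-tetramethyl-1,3,2-dioxaborolan-2-yloxy)hex-5-yn-1-yl]phenyl pivalate (not isolated) | COc1cc(CC[C@H](OB2OC(C)(C)C(C)(C)O2)CC#C)ccc1OC(=O)C(C)(C)C | intermediate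
7 | 4-[(3S)-3-hydroxyhex-5-yn-1-yl]-2-methoxyphenyl pivalate | COc1cc(CC[C@H](O)CC#C)ccc1OC(=O)C(C)(C)C | intermediate
8 | (4-benzyloxy-3-methoxyphenyl)methanol | COc1cc(CO)ccc1OCc1ccccc1 | starting material
9 | (4-benzyloxy-3-methoxyphenyl)methyl 2,2,2-trichloroacetimidate | COc1cc(COC(=N)C(Cl)(Cl)Cl)ccc1OCc1ccccc1 | intermediate
10 | 4-[(3S)-3-[(4-benzyloxy-3-methoxyphenyl)methoxy]hex-5-yn-1-yl]-2-methoxyphenyl pivalate | COc1cc(CC[C@H](OCc2ccc(OCc3ccccc3)c(OC)c2)CC#C)ccc1OC(=O)C(C)(C)C | intermediate
11 | (4S)-4-[(4-benzyloxy-3-methoxyphenyl)methoxy]-6-(3-methoxy-4-pivaloyloxyphenyl)hex-1-en-2-yl acetate | COc1cc(CC[C@H](OCc2ccc(OCc3ccccc3)c(OC)c2)CC(OC(C)=O)=C)ccc1OC(=O)C(C)(C)C | intermediate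
12 | (E)-[(4-benzyloxy-3-methoxyphenyl)methylidene][(3S)-5-acetoxy-1-(3-methoxy-4-pivaloyloxyphenyl)hex-5-en-3-yl]oxonium (not isolated) | COc1cc(CC[C@H](/[O+]=C/c2ccc(OCc3ccccc3)c(OC)c2)CC(OC(C)=O)=C)ccc1OC(=O)C(C)(C)C | intermediate
13 | 4-{2-[(2S,6S)-6-(4-benzyloxy-3-methoxyphenyl)-4-oxooxan-2-yl]ethyl}-2-methoxyphenyl pivalate | COc1cc(CC[C@H]2CC(=O)C[C@@H](c3ccc(OCc4ccccc4)c(OC)c3)O2)ccc1OC(=O)C(C)(C)C | intermediate
14 | 4-{2-[(2S,4S,6S)-6-(4-benzyloxy-3-methoxyphenyl)-4-hydroxyoxan-2-yl]ethyl}-2-methoxyphenyl pivalate (not isolated) | COc1cc(CC[C@H]2C[C@H](O)C[C@@H](c3ccc(OCc4ccccc4)c(OC)c3)O2)ccc1OC(=O)C(C)(C)C | intermediate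
15 | 4-{2-[(2S,4S,6S)-6-(4-benzyloxy-3-methoxyphenyl)-4-hydroxyoxan-2-yl]ethyl}-2-methoxyphenol | COc1cc(CC[C@H]2C[C@H](O)C[C@@H](c3ccc(OCc4ccccc4)c(OC)c3)O2)ccc1O | intermediate
16 | 4-{2-[(2S,4S,6S)-4-hydroxy-6-(4-hydroxy-3-methoxyphenyl)oxan-2-yl]ethyl}-2-methoxyphenol | COc1cc(CC[C@H]2C[C@H](O)C[C@@H](c3ccc(O)c(OC)c3)O2)ccc1O | target

Total step count: 9
Longest linear sequence: 8 steps (steps 1–3 and 5–9, from 1); step 4 is the one-step side branch.

Steps most likely to fail

1. Step 7. The mediator may not be turned over cleanly (DDQ reduced at the cathode, or acetyl transfer to the hydroquinone), or oxidation may over-run at the anode (direct oxidation of the enol acetate, or further oxidation at C6–H of the product). The fallback closes the ring by C–O instead of C–C bond formation, using known chemistry, and sets out from aldehyde 4 and benzylic alcohol 8. Alcohol 8 would be oxidised with MnO2 in CH2Cl2 to 4-benzyloxy-3-methoxybenzaldehyde F1. Claisen–Schmidt condensation of F1 with excess acetone (aq NaOH) would give (E)-4-(4-benzyloxy-3-methoxyphenyl)but-3-en-2-one F2. The diisopinocampheylboron enolate of F2 (Ipc2BCl of the antipode matched to Re-face addition, Et3N, Et2O, −78 °C) would be added to aldehyde 4 to give 4-[(3S,6E)-7-(4-benzyloxy-3-methoxyphenyl)-3-hydroxy-5-oxohept-6-en-1-yl]-2-methoxyphenyl pivalate F3. Acid-mediated oxa-Michael addition (Amberlyst-15, CH2Cl2, rt) under thermodynamic control should then close the oxane with both substituents equatorial, returning to the route at ketone 13. The enantiomeric purity of F3 would have to be checked, since this aldol is expected to be less selective than step 3.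

2. Step 3. Facial discrimination by the chiral acid may be incomplete with an unbranched, flexible aliphatic aldehyde. This cannot be corrected later, because C6 and C4 are relayed from C2 and the minor series is therefore enantiomeric, not diastereomeric. The fallback replaces Brønsted-acid catalysis by copper catalysis with a silyl-propargyl borolane and sets out from aldehyde 4. Addition of trimethyl[3-(4,4,5,5-tetramethyl-1,3,2-dioxaborolan-2-yl)prop-1-yn-1-yl]silane with Cu(O2CCHMe2)2, catalytic LiOtBu and the MeO-BIBOP ligand antipode that gives the S alcohol (THF, low temperature) would give 4-[(3S)-3-hydroxy-6-(trimethylsilyl)hex-5-yn-1-yl]-2-methoxyphenyl pivalate F4. Removal of the silyl group with Bu4NF buffered with AcOH (THF, 0 °C), which should spare the aryl pivalate, returns to the route at alcohol 7.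

3. Step 5. Acid-triggered self-condensation of the very electron-rich benzyl donor, or its rearrangement to the N-benzyl trichloroacetamide, may outrun alkylation of the secondary alcohol. The fallback uses neutral benzyl transfer from an oxyquinolinium salt instead of acid activation of an imidate and sets out from alcohol 8 and alcohol 7. Alcohol 8 would be coupled with 2-chloro-4-methylquinoline (KOH, 18-crown-6, toluene, reflux) to give 2-[(4-benzyloxy-3-methoxyphenyl)methoxy]-4-methylquinoline F5. Treating 7 and F5 with MeOTf and MgO in PhCF3 at rt (N-methylation, then transfer of the benzyl cation to the alcohol) should give ether 10, where the route is rejoined.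

Further compounds
F1 | step 7 | 4-benzyloxy-3-methoxybenzaldehyde | COc1cc(C=O)ccc1OCc1ccccc1
F2 | step 7 | (E)-4-(4-benzyloxy-3-methoxyphenyl)but-3-en-2-one | COc1cc(/C=C/C(C)=O)ccc1OCc1ccccc1
F3 | step 7 | 4-[(3S,6E)-7-(4-benzyloxy-3-methoxyphenyl)-3-hydroxy-5-oxohept-6-en-1-yl]-2-methoxyphenyl pivalate | COc1cc(CC[C@H](O)CC(=O)/C=C/c2ccc(OCc3ccccc3)c(OC)c2)ccc1OC(=O)C(C)(C)C
F4 | step 3 | 4-[(3S)-3-hydroxy-6-(trimethylsilyl)hex-5-yn-1-yl]-2-methoxyphenyl pivalate | COc1cc(CC[C@H](O)CC#C[Si](C)(C)C)ccc1OC(=O)C(C)(C)C
F5 | step 5 | 2-[(4-benzyloxy-3-methoxyphenyl)methoxy]-4-methylquinoline | COc1cc(COc2cc(C)c3ccccc3n2)ccc1OCc1ccccc1
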